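Between 20.0 h and 30.0 h in the red run, the over-reaction product gained 5.8 percentage points while target lost 2.4 points. Over-reaction gained more than target lost, so target was still being formed, and I began from these two columns.

| setting | red | north-west | north |
|---|---|---|---|
| starting material | 0.051 M | 0.051 M | 0.012 M |
| reagent | 0.0612 M | 0.0612 M | 0.250 M |
| second substrate | 0.0255 M | 0.0255 M | 0.0255 M |
| third substrate | 0.17 M | 0.255 M | 0.255 M |
| remark | run made earlier |  |  |
| time |  | 50 h | 50 h |

- red (time / h: target / %, over-reaction product / %): 2.50: 7.2, 0; 4.00: 10.3, 1.2; 6.00: 13.5, 1.6; 8.00: 16.1, 2.4; 12.0: 19.3, 5.3; 20.0: 19.0, 10.6; 30.0: 16.6, 16.4

(readings scatter by 0.5 percentage points)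

* the flask that ends with the higher share of target in all that became target or over-reaction product, or "neither" when 2 percentage points or less lies between them (north-west / north / neither)
* share of target in all that became target or over-reaction product, north-west
* share of target in all that became target or over-reaction product, north

- the numbers in the tables scatter by 0.5 percentage points (one standard deviation)

I divided the gain in over-reaction product by the time and by the mean target between those readings, and got 0.0326 h⁻¹. This is my clock, the first-order decay constant of target, assuming that over-reaction depends on target and nothing else. On these readings target has a half-life of about 21.3 h. A portion of target of a given age survives as exp(−k·age), so I took the share in a flask as exp(−k·age) at the age of its middle portion.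

Now I read the sum of the columns. It stood at 15.1% at 6.00 h and 18.5% at 8.00 h, against 33.0% at the last reading, so in red half of that last sum had formed by about 7.00 h. Taking that mark for north-west, I reckoned 24.6%.

For north, the sum at the first reading of red, divided by its time, gives a formation constant of 0.0288 h⁻¹. I scaled this with c(reagent), which at the charge in north is 4.08 times that in red, and held it there as if c(reagent) did not fall, and by this estimate the middle of formation came at 5.89 h. North then comes to 23.8%, and my call was neither.

The forecast differs from me on all three: north-west, with 18% and 10%, holding for north that “target is made earlier and has longer to over-react”.

The flask gave neither: north-west 26.7%, north 27.3%.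

    third substrate + reagent → third product (k = 0.00505 L mol⁻¹ min⁻¹)
    starting material + reagent → target (k = 0.00958 L mol⁻¹ min⁻¹)
    target → over-reaction product (k = 5.57 × 10⁻⁴ min⁻¹)
    second substrate + reagent → second product (k = 0.00684 L mol⁻¹ min⁻¹)

In north-west, half of the turnover to target up to the asked time was done by 5.95 h, earlier than the same mark for over-reaction at 22.7 h. Target there was made 3.43 times faster than it was used up at 6.31 h, but at 50.0 h that ratio was 0.0737. With this 5.95 h, my clock gives 23.8% for north-west against 26.7%. For the same flask read at 30 h, keeping that mark although it was taken up to the asked time, my clock gives 45.7% against the simulated 48.9%.

All runs are calculated on assumed constants.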